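The route rests on cutting ring C (O1–C2–C3–C4–C4a–C8a) at O1–C2 and C4–C4a. C4, taken as a ketone, and the tertiary C2 stand in a 1,3-relation, which is the retron of a 3-methylbut-2-enoyl unit. In the precursor, C4a is the only hydrogen-bearing carbon of ring A and lies next to O1. One acid-mediated operation, Friedel–Crafts acylation then 6-endo oxa-Michael closure, therefore fuses 3-methylbut-2-enoic acid onto the complete dihydrochalcone. The precursor carries a single free phenol and the other two oxygens are methyl ethers, so only one pyranone can form. Chelation-directed demethylation and a catalyst-controlled transfer hydrogenation of the ring ketone then set (R)-C4.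

Key step: step 3

Remark: bicyclic compounds carry chroman numbering (O1, C2, C3, C4, C4a, C5–C8, C8a) and monocyclic ones carry primed dihydrochalcone numbering. The only stereocenter of the target, C4, reads as R from the given SMILES (priorities OH > C4a > C3 > H).

Step 1
Reactants: 1 4-hydroxy-2,6-dimethoxybenzaldehyde
Product: 3 3,5-dimethoxy-4-methylphenol, via benzylic alcohol 2 (not isolated)
Conditions: H2 (4 bar), Pd/C, AcOH, 25 °C
Reagents that add atoms: none
Why: Catalytic hydrogenation followed by benzylic hydrogenolysis: the aldehyde is reduced to the electron-rich p-hydroxybenzyl alcohol 2, whose C–O bond is cleaved readily on palladium in acidic medium, which leaves a methyl group between the two methoxy groups and the free OH para to it.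

Step 2
Reactants: 3 3,5-dimethoxy-4-methylphenol; 4 3-phenylpropanoic acid
Product: 5 1-(6-hydroxy-2,4-dimethoxy-3-methylphenyl)-3-phenylpropan-1-one
Conditions: BF3·OEt2 (solvent), 85 °C; aq. NaOAc work-up
Reagents that add atoms: none
Why: Friedel–Crafts acylation (directly or through the aryl ester and a Fries shift) of a highly activated phenol: the two open positions of mirror-symmetric 3 are equivalent and ortho to the OH, so one ketone should result, the first acyl group slows a second acylation, and BF3 is too weak to cyclise 4 to 1-indanone.

Step 3
Reactants: 5 1-(6-hydroxy-2,4-dimethoxy-3-methylphenyl)-3-phenylpropan-1-one; 6 3-methylbut-2-enoic acid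
Product: 8 5,7-dimethoxy-2,2,6-trimethyl-8-(3-phenylpropanoyl)chroman-4-one, via aryl enone 7 (not isolated)
Conditions: P2O5/MeSO3H (1:10 w/w), 60 °C; ice-water quench
Reagents that add atoms: none
Why: The dehydrating acid turns 6 into its mixed anhydride/acylium ion, which acylates C5' of 5 (directly or through the 6'-O-ester and a Fries shift), making the C4–C4a bond and giving enone 7. The acid-activated enone is then attacked at its tertiary β-carbon by the neighbouring 6'-OH, which makes the O1–C2 bond. This is the known tandem Friedel–Crafts acylation/oxa-Michael annulation of phenols with 3-methylbut-2-enoic acid to 2,2-dimethylchroman-4-ones, a formal [3+3] union of a C,O-bisnucleophile and a 1,3-biselectrophile. The single new ring, six-membered ring C, closes in the 6-endo-trig mode. No stereocenter is created, since C4 arrives as a ketone and C2 bears two identical methyl groups, so C4 is left to the catalyst of step 5. Site selectivity is secured because C5' is the only ring A carbon bearing hydrogen, oxygen selectivity because 6'-OH is the only free phenol (the 4'-oxygen, which would give the 8-methyl-6-acyl isomer, is a methyl ether), and acylation should win over conjugate alkylation (dihydrocoumarin formation) thanks to the dehydrating medium and the crowding that a quaternary benzylic carbon would suffer between 4'-OMe and 6'-OH.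

Step 4
Reactants: 8 5,7-dimethoxy-2,2,6-trimethyl-8-(3-phenylpropanoyl)chroman-4-one
Product: 10 5,7-dihydroxy-2,2,6-trimethyl-8-(3-phenylpropanoyl)chroman-4-one, via bis(dichloroboryl) ether 9 (not isolated)
Conditions: BCl3 (4 equiv), CH2Cl2, −78 → 0 °C; then H2O
Reagents that add atoms: boron trichloride ClB(Cl)Cl (boron and chlorine of intermediate 9 only; 10 keeps none of them)
Why: Chelation-directed aryl methyl ether cleavage: each methoxy group lies ortho (peri) to a ketone, so BCl3 bound to that carbonyl activates it within a six-membered chelate for SN2 attack of chloride on the methyl carbon, whereas the tertiary O1–C2 bond, whose ionisation is disfavoured by the boron-complexed C4 carbonyl two bonds away, should stay intact at low temperature.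

Step 5
Reactants: 10 5,7-dihydroxy-2,2,6-trimethyl-8-(3-phenylpropanoyl)chroman-4-one
Product: 11 1-[(4R)-4,5,7-trihydroxy-2,2,6-trimethyl-3,4-dihydro-2H-chromen-8-yl]-3-phenylpropan-1-one (target)
Conditions: RuCl[(R,R)-TsDPEN](p-cymene) (2 mol %), HCO2H/Et3N (1:1), EtOAc, 30 °C; neutral work-up, base-washed silica
Reagents that add atoms: none
Why: Noyori–Ikariya asymmetric transfer hydrogenation: the (R,R)-configured ruthenium hydride delivers hydrogen to the face of the planar, ring-held C4 ketone that places the fused arene next to the η6-cymene ligand, the sense that converts 4-chromanone into (R)-chroman-4-ol, while the acyclic C8 ketone, flanked by O1 and the chelating 7-OH, is too shielded to reach the same transition state, and the near-neutral formate medium spares the ionisable benzylic alcohol.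

Compound list
1 | 4-hydroxy-2,6-dimethoxybenzaldehyde | COc1cc(O)cc(OC)c1C=O | starting material
2 | 4-(hydroxymethyl)-3,5-dimethoxyphenol | COc1cc(O)cc(OC)c1CO | intermediate
3 | 3,5-dimethoxy-4-methylphenol | COc1cc(O)cc(OC)c1C | intermediate
4 | 3-phenylpropanoic acid | OC(=O)CCc1ccccc1 | starting material
5 | 1-(6-hydroxy-2,4-dimethoxy-3-methylphenyl)-3-phenylpropan-1-one | COc1cc(O)c(C(=O)CCc2ccccc2)c(OC)c1C | intermediate
6 | 3-methylbut-2-enoic acid | CC(C)=CC(=O)O | starting material
7 | 1-[2-hydroxy-4,6-dimethoxy-5-methyl-3-(3-phenylpropanoyl)phenyl]-3-methylbut-2-en-1-one | COc1c(C)c(OC)c(C(=O)CCc2ccccc2)c(O)c1C(=O)C=C(C)C | intermediate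
8 | 5,7-dimethoxy-2,2,6-trimethyl-8-(3-phenylpropanoyl)chroman-4-one | COc1c(C)c(OC)c(C(=O)CCc2ccccc2)c2OC(C)(C)CC(=O)c12 | intermediate
9 | 5,7-bis(dichloroboryloxy)-2,2,6-trimethyl-8-(3-phenylpropanoyl)chroman-4-one | Cc1c(OB(Cl)Cl)c(C(=O)CCc2ccccc2)c2OC(C)(C)CC(=O)c2c1OB(Cl)Cl | intermediate
10 | 5,7-dihydroxy-2,2,6-trimethyl-8-(3-phenylpropanoyl)chroman-4-one | Cc1c(O)c(C(=O)CCc2ccccc2)c2OC(C)(C)CC(=O)c2c1O | intermediate
11 | 1-[(4R)-4,5,7-trihydroxy-2,2,6-trimethyl-3,4-dihydro-2H-chromen-8-yl]-3-phenylpropan-1-one | Cc1c(O)c(C(=O)CCc2ccccc2)c2c(c1O)[C@H](O)CC(C)(C)O2 | target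

Total step count: 5. Longest linear sequence: 5 (1 → 3 → 5 → 8 → 10 → 11).

Steps most likely to fail

Step 3. C-acylation at the crowded C5' of a ring that already bears an acyl group may be sluggish. Ipso-protonation at C1' in the strong acid could also strip off the 3-phenylpropanoyl group by a retro-Friedel–Crafts process. The fallback inverts the order of the two acylations, setting out from 3 and returning at 8. The more nucleophilic phenol 3 is annulated with 6 in P2O5/MeSO3H to 5,7-dimethoxy-2,2,6-trimethylchroman-4-one F1. Both ring bonds are still made in one operation, and the single free OH gives the same regiochemical security. The sole remaining position C8 is then acylated with 3-phenylpropanoyl chloride and SnCl4 in CH2Cl2 at 0 °C.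

Step 5. Discrimination between the two chelated ketones may be poor. The acidic acylphenol units may sequester the ruthenium catalyst. The product may ionise at C4 toward an ortho-quinone methide, which would cause racemisation, dehydration or over-reduction. The fallback removes the free phenols before the reduction, setting out from 10 and returning at 11. Silylation (TBSOTf, 2,6-lutidine, CH2Cl2) gives 5,7-bis(tert-butyldimethylsilyloxy)-2,2,6-trimethyl-8-(3-phenylpropanoyl)chroman-4-one F2. Corey–Bakshi–Shibata reduction with (S)-2-methyl-CBS-oxazaborolidine and BH3·SMe2 at −20 °C should give the (4R)-alcohol F3. Here the arene acts as the large group, the sense known for aryl alkyl ketones, and the C8 ketone is buried between O1 and the 7-silyloxy group. Buffered fluoride (TBAF/AcOH, THF, 0 °C) then frees both phenols.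

Step 4. The Lewis acid may open the pyranone by a retro-oxa-Michael process once the 5-oxygen is free. Re-closure on the wrong oxygen would then erode the regiochemistry, and cleavage of the hindered 7-OMe may stay incomplete. The fallback takes the methyl groups off before any pyranone exists, setting out from 5 and returning at 10. BBr3 in CH2Cl2 gives 2',4',6'-trihydroxy-3'-methyldihydrochalcone F4. F4 is annulated with 6 in P2O5/MeSO3H without protecting groups. This should give 10 together with the isomer closed on the 4'-oxygen, 5,7-dihydroxy-2,2,8-trimethyl-6-(3-phenylpropanoyl)chroman-4-one F5. The two are separated by chromatography. F5 is returned to the acid medium for ring opening and re-closure (Wessely–Moser-type equilibration) to feed more 10.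

Further compounds
F1 | step 3 | 5,7-dimethoxy-2,2,6-trimethylchroman-4-one | COc1cc2OC(C)(C)CC(=O)c2c(OC)c1C
F2 | step 5 | 5,7-bis(tert-butyldimethylsilyloxy)-2,2,6-trimethyl-8-(3-phenylpropanoyl)chroman-4-one | Cc1c(O[Si](C)(C)C(C)(C)C)c(C(=O)CCc2ccccc2)c2OC(C)(C)CC(=O)c2c1O[Si](C)(C)C(C)(C)C
F3 | step 5 | 1-[(4R)-5,7-bis(tert-butyldimethylsilyloxy)-4-hydroxy-2,2,6-trimethyl-3,4-dihydro-2H-chromen-8-yl]-3-phenylpropan-1-one | Cc1c(O[Si](C)(C)C(C)(C)C)c(C(=O)CCc2ccccc2)c2c(c1O[Si](C)(C)C(C)(C)C)[C@H](O)CC(C)(C)O2
F4 | step 4 | 2',4',6'-trihydroxy-3'-methyldihydrochalcone | Cc1c(O)cc(O)c(C(=O)CCc2ccccc2)c1O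
F5 | step 4 | 5,7-dihydroxy-2,2,8-trimethyl-6-(3-phenylpropanoyl)chroman-4-one | Cc1c(O)c(C(=O)CCc2ccccc2)c(O)c2C(=O)CC(C)(C)Oc12
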